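**Retrosynthetic overview**

1. The target is ECG-(4β→6)-ECG-(4β→8)-ECG (ECG = (−)-epicatechin 3-O-gallate; every unit 2R,3R, both interflavan bonds trans to the neighbouring C3 ester). The last step is hydrogenolysis of twenty-one benzyl ethers and one C8 bromide.
2. Key disconnection (step 13): ring C of the middle unit (O1–C2–C3–C4–C4a–C8a), its C3 gallate and the C4–C8 bond to the lower unit are made together. The precursors are a cis-2-aryl-2,3-dihydrobenzofuran-3-carbaldehyde (five-membered ring O1–C2–C3–C3a–C7a, one atom fewer), galloyl chloride and benzylated ECG.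
3. Enabling feature: ring A of the middle unit carries oxygen on C5, C7 and C8a, i.e. on both ortho positions and the para position of C4a. C4a can therefore shift from C3 to the formyl-derived carbon (future C4) through a phenonium-type bridge. The C3 gallate carbonyl then spans C3/C4 as a dioxolanylium ion and steers the lower unit to the 4β face.
4. Upper bond: the C4 cation of benzylated ECG (DDQ acetal) attacks C5 of the dihydrobenzofuran, whose C7 is blocked by bromine; this fixes the 4→6 connectivity. Benzylated ECG comes from (−)-epicatechin by benzylation and galloylation. The dihydrobenzofuran comes from enantioselective Rh-carbenoid C–H insertion of an aryldiazoacetate built from 3,5-bis(benzyloxy)phenol, oxalyl chloride and 3,4-bis(benzyloxy)benzyl chloride.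
5. Ring order: the pyran rings of the upper and lower units come from (−)-epicatechin; a benzofuran-2,3-dione ring is made and opened in step 5; the dihydrofuran ring is closed in step 8 and expanded to the middle pyran ring in step 13.

Key step: step 13

Assumption: the enantiomer of Rh2(PTTL)4 in step 8 is chosen to deliver the (2S,3R)-cis ester 15.

**Step 1**
Reactants: 1 (−)-epicatechin
Product: 2 5,7,3',4'-tetra-O-benzyl-(−)-epicatechin
Conditions: BnBr (4.4 equiv), K2CO3, DMF, 0 °C to rt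
Reagents that add atoms: benzyl bromide, BrCc1ccccc1
Why: Williamson etherification of the four phenols under mild carbonate conditions, which do not deprotonate the secondary C3 alcohol, should leave that hydroxyl group free and the (2R,3R) stereocentres untouched.

**Step 2**
Reactants: 3 3,4,5-tris(benzyloxy)benzoic acid; 4 oxalyl chloride
Product: 5 3,4,5-tris(benzyloxy)benzoyl chloride
Conditions: (COCl)2, DMF (cat.), CH2Cl2, 0 °C to rt
Reagents that add atoms: none
Why: standard acyl chloride formation through the Vilsmeier-type chloroiminium catalyst.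

**Step 3**
Reactants: 2 5,7,3',4'-tetra-O-benzyl-(−)-epicatechin; 5 3,4,5-tris(benzyloxy)benzoyl chloride
Product: 6 hepta-O-benzyl-ECG
Conditions: Et3N, DMAP (cat.), CH2Cl2, 0 °C to rt
Reagents that add atoms: none
Why: DMAP-catalysed O-acylation (nucleophilic acyl substitution) of the only free hydroxyl group, the secondary C3 alcohol, does not touch the C3–O bond and so retains the (2R,3R) configuration.

**Step 4**
Reactants: 6 hepta-O-benzyl-ECG
Product: 7 (2R,3R,4S)-4-(2-ethoxyethoxy) derivative of 6 (4β-alkoxy; 3,4-trans)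
Conditions: DDQ, 2-ethoxyethanol, CH2Cl2, rt
Reagents that add atoms: 2-ethoxyethanol, CCOCCO
Why: DDQ benzylic oxidation abstracts hydride from C4 (cation stabilised by the 5,7-dibenzyloxy ring A) and the alcohol adds anti to the C3 ester, which sets the new C4 stereocentre 3,4-trans.

**Step 5**
Reactants: 8 3,5-bis(benzyloxy)phenol; 4 oxalyl chloride
Product: 10 methyl 2-[2,4-bis(benzyloxy)-6-hydroxyphenyl]-2-oxoacetate, via benzofuran-2,3-dione 9 (not isolated)
Conditions: (COCl)2, Et2O, 0 °C to rt; then MeOH, rt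
Reagents that add atoms: methanol, CO
Why: O-acylation followed by intramolecular Friedel–Crafts acylation at either of the two equivalent ortho carbons gives the benzofurandione, whose strained aryl lactone is opened by methanol (transesterification) to the ortho-hydroxyaryl glyoxylate.

**Step 6**
Reactants: 10 methyl 2-[2,4-bis(benzyloxy)-6-hydroxyphenyl]-2-oxoacetate; 11 3,4-bis(benzyloxy)benzyl chloride
Product: 12 methyl 2-{2,4-bis(benzyloxy)-6-[3,4-bis(benzyloxy)benzyloxy]phenyl}-2-oxoacetate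
Conditions: K2CO3, DMF, 60 °C
Reagents that add atoms: none
Why: Williamson etherification of the only free phenol with the benzylic chloride installs the future C2 carbon and ring B, and the aryl glyoxylate has no enolisable position that could interfere.

**Step 7**
Reactants: 12 methyl 2-{2,4-bis(benzyloxy)-6-[3,4-bis(benzyloxy)benzyloxy]phenyl}-2-oxoacetate
Product: 14 methyl 2-diazo-2-{2,4-bis(benzyloxy)-6-[3,4-bis(benzyloxy)benzyloxy]phenyl}acetate, via tosylhydrazone 13 (not isolated)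
Conditions: TsNHNH2, MeOH, 50 °C; then DBU, CH2Cl2, 0 °C to rt
Reagents that add atoms: p-toluenesulfonyl hydrazide, Cc1ccc(cc1)S(=O)(=O)NN
Why: condensation at the ketone carbonyl followed by base-induced loss of sulfinate (Bamford–Stevens-type diazo formation) is a standard route to aryldiazoacetates.

**Step 8**
Reactants: 14 methyl 2-diazo-2-{2,4-bis(benzyloxy)-6-[3,4-bis(benzyloxy)benzyloxy]phenyl}acetate
Product: 15 methyl (2S,3R)-4,6-bis(benzyloxy)-2-[3,4-bis(benzyloxy)phenyl]-2,3-dihydro-1-benzofuran-3-carboxylate (2,3-cis)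
Conditions: Rh2(PTTL)4 (dirhodium tetrakis[N-phthaloyl-tert-leucinate], 1 mol %, antipode giving the (2S,3R) product), toluene, −60 °C
Reagents that add atoms: none
Why: intramolecular 1,5 C–H insertion of the donor/acceptor dirhodium carbenoid into the benzylic C–H of the 3,4-bis(benzyloxy)benzyl ether (more hydridic than that of the flanking O-benzyl group) closes the dihydrofuran ring, the concerted insertion giving the 2,3-cis isomer while the chiral carboxylate ligands set both new stereocentres.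

**Step 9**
Reactants: 15 methyl (2S,3R)-cis-dihydrobenzofuran-3-carboxylate
Product: 16 [(2S,3S)-4,6-bis(benzyloxy)-2-[3,4-bis(benzyloxy)phenyl]-2,3-dihydro-1-benzofuran-3-yl]methanol (2,3-cis)
Conditions: LiAlH4, THF, −20 °C
Reagents that add atoms: none
Why: hydride reduction of the methyl ester to the primary alcohol, run cold so that no base can epimerise the cis C3 centre, which is no longer acidic afterwards.

**Step 10**
Reactants: 16 cis-dihydrobenzofuran-3-ylmethanol
Product: 17 [(2S,3S)-4,6-bis(benzyloxy)-2-[3,4-bis(benzyloxy)phenyl]-7-bromo-2,3-dihydro-1-benzofuran-3-yl]methanol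
Conditions: NBS, CH2Cl2, −78 to −40 °C
Reagents that add atoms: N-bromosuccinimide, O=C1CCC(=O)N1Br
Why: electrophilic aromatic bromination should go to C7, the less hindered of the two free ring A positions (ortho to the ring oxygen, para to the C4 benzyloxy group), by analogy with the C8-selective bromination of 5,7-dibenzyloxyflavans, and so blocks the future C8 of the middle unit.

**Step 11**
Reactants: 17 7-bromo-cis-dihydrobenzofuran-3-ylmethanol; 7 4β-(2-ethoxyethoxy)-hepta-O-benzyl-ECG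
Product: 18 hepta-O-benzyl-ECG unit 4β-linked through its C4 (trans to its C3 gallate) to C5 of [(2S,3S)-4,6-bis(benzyloxy)-2-[3,4-bis(benzyloxy)phenyl]-7-bromo-2,3-dihydro-1-benzofuran-3-yl]methanol
Conditions: TMSOTf (cat.), 4 Å MS, CH2Cl2, −78 °C, 17 in excess
Reagents that add atoms: none
Why: Lewis-acid ionisation of the C4 acetal gives the flavan-4-yl cation, bridged by the C3 gallate as a dioxolanylium ion, which undergoes Friedel–Crafts alkylation by C5 of 17 (the only unblocked ring A carbon) from the face anti to the C3 oxygen, setting the upper C4 as 4β, while any O-alkylation of the primary alcohol is reversible under the same conditions and should drain to the C-aryl product.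

**Step 12**
Reactants: 18 dimer alcohol
Product: 19 the corresponding aldehyde (dihydrobenzofuran part (2S,3R)-3-carbaldehyde; 2,3-cis)
Conditions: Dess–Martin periodinane, NaHCO3, CH2Cl2, 0 °C; used at once without chromatography
Reagents that add atoms: none
Why: Dess–Martin oxidation of the primary alcohol under buffered, non-basic conditions should give the aldehyde without epimerising the cis C3 centre next to the formyl group.

**Step 13**
Reactants: 19 dimer aldehyde; 5 3,4,5-tris(benzyloxy)benzoyl chloride; 6 hepta-O-benzyl-ECG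
Product: 22 benzyl-protected 8-bromo trimer [hepta-O-benzyl-ECG]-(4β→6)-[8-bromo-hepta-O-benzyl-ECG]-(4β→8)-[hepta-O-benzyl-ECG], via chloroalkyl gallate 20 (not isolated), via dioxolanylium triflate 21 (not isolated)
Conditions: 5 (1.0 equiv), ZnCl2 (5 mol %), CH2Cl2, −20 °C; then 6 (3 equiv), 2,6-di-tert-butyl-4-methylpyridine, AgOTf, 4 Å MS, −78 to −30 °C
Reagents that add atoms: none
Why: Proposed new method: ZnCl2-catalysed addition of 5 across the formyl group gives the 1-chloroalkyl gallate 20; AgOTf then abstracts chloride while the ring A carbon C3a (future C4a) bridges to the acyloxy-bearing carbon through a phenonium-type transition state, so that a Wagner–Meerwein 1,2-aryl shift turns the five-membered ring O1–C2–C3–C3a–C7a into the six-membered ring C (O1–C2–C3–C4–C4a–C8a) with the former formyl carbon inserted as C4. As the aryl group leaves C3, the gallate carbonyl oxygen closes on C3 from the opposite face (5-exo closure, inversion at C3) to give the cis-fused 2-aryl-1,3-dioxolan-2-ylium ion 21, which C8 of 6 opens at the benzylic C4 from the face anti to the C3 oxygen in a Friedel–Crafts alkylation. The closest known reaction types are neophyl-type 1,2-aryl shifts of beta-aryl cations, 1-chloroalkyl ester formation from aldehydes and acid chlorides, acyloxonium neighbouring-group participation (Prévost–Woodward, 1,2-trans glycosylation, the invertive rearrangement of enol ester epoxides to alpha-acyloxy ketones) and the Lewis-acid coupling of 3-O-acyl flavan-4-yl cations with flavan nucleophiles. C2 is a spectator and keeps its configuration; C3 is set by the stereospecific inversion at the migration origin, so the cis dihydrobenzofuran gives the 2,3-cis flavan; C4 is set 3,4-trans by anti opening of the dioxolanylium ion. The step needs aryl migration to outrun 1,2-hydride shift, C2 migration and direct capture of the acyloxycarbenium carbon, which the oxygen substituents on both ortho positions and the para position of the migrating carbon should secure by stabilising the bridged arenium ion; the carbonyl oxygen must also win the opening at C3, which its five-membered tether should secure. Attack through C8 rather than C6 of 6 follows the inherent preference of 5,7-dibenzyloxyflavans, excess 6 suppresses capture by ring A of a second substrate molecule, and the buffered cold medium should keep the benzyl ethers and the existing interflavan bond intact.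

**Step 14**
Reactants: 22 benzyl-protected 8-bromo trimer
Product: 23 ECG-(4β→6)-ECG-(4β→8)-ECG (CNP0183218.1)
Conditions: H2 (1 atm), Pd(OH)2/C, Et3N, THF/MeOH, rt
Reagents that add atoms: none
Why: catalytic hydrogenolysis should cleave the twenty-one benzyl ethers and the aryl C–Br bond (hydrodehalogenation, HBr taken up by Et3N) without touching the gallate esters, the interflavan bonds or any stereocentre.

**Compound list**

1 | (−)-epicatechin, (2R,3R)-2-(3,4-dihydroxyphenyl)chroman-3,5,7-triol | O[C@@H]1Cc2c(O)cc(O)cc2O[C@@H]1c1ccc(O)c(O)c1 | starting material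

2 | 5,7,3',4'-tetra-O-benzyl-(−)-epicatechin, (2R,3R)-5,7-bis(benzyloxy)-2-[3,4-bis(benzyloxy)phenyl]chroman-3-ol | O[C@@H]1Cc2c(OCc5ccccc5)cc(OCc5ccccc5)cc2O[C@@H]1c1ccc(OCc5ccccc5)c(OCc5ccccc5)c1 | intermediate

3 | 3,4,5-tris(benzyloxy)benzoic acid | OC(=O)c1cc(OCc2ccccc2)c(OCc2ccccc2)c(OCc2ccccc2)c1 | starting material

4 | oxalyl chloride | ClC(=O)C(Cl)=O | starting material

5 | 3,4,5-tris(benzyloxy)benzoyl chloride | ClC(=O)c1cc(OCc2ccccc2)c(OCc2ccccc2)c(OCc2ccccc2)c1 | intermediate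

6 | hepta-O-benzyl-ECG, (2R,3R)-5,7-bis(benzyloxy)-2-[3,4-bis(benzyloxy)phenyl]chroman-3-yl 3,4,5-tris(benzyloxy)benzoate | O=C(O[C@@H]1Cc2c(OCc5ccccc5)cc(OCc5ccccc5)cc2O[C@@H]1c1ccc(OCc5ccccc5)c(OCc5ccccc5)c1)c1cc(OCc5ccccc5)c(OCc5ccccc5)c(OCc5ccccc5)c1 | intermediate

7 | (2R,3R,4S)-5,7-bis(benzyloxy)-2-[3,4-bis(benzyloxy)phenyl]-4-(2-ethoxyethoxy)chroman-3-yl 3,4,5-tris(benzyloxy)benzoate (4β-alkoxy, 3,4-trans) | O=C(O[C@@H]1[C@@H](OCCOCC)c2c(OCc5ccccc5)cc(OCc5ccccc5)cc2O[C@@H]1c1ccc(OCc5ccccc5)c(OCc5ccccc5)c1)c1cc(OCc5ccccc5)c(OCc5ccccc5)c(OCc5ccccc5)c1 | intermediate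

8 | 3,5-bis(benzyloxy)phenol | Oc1cc(OCc2ccccc2)cc(OCc2ccccc2)c1 | starting material

9 | 4,6-bis(benzyloxy)-1-benzofuran-2,3-dione | O=C1Oc2cc(OCc3ccccc3)cc(OCc3ccccc3)c2C1=O | intermediate

10 | methyl 2-[2,4-bis(benzyloxy)-6-hydroxyphenyl]-2-oxoacetate | COC(=O)C(=O)c1c(O)cc(OCc2ccccc2)cc1OCc1ccccc1 | intermediate

11 | 3,4-bis(benzyloxy)benzyl chloride | ClCc1ccc(OCc2ccccc2)c(OCc2ccccc2)c1 | starting material

12 | methyl 2-{2,4-bis(benzyloxy)-6-[3,4-bis(benzyloxy)benzyloxy]phenyl}-2-oxoacetate | COC(=O)C(=O)c1c(OCc2ccc(OCc3ccccc3)c(OCc3ccccc3)c2)cc(OCc2ccccc2)cc1OCc1ccccc1 | intermediate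

13 | p-toluenesulfonylhydrazone of 12 at the ketone carbon | COC(=O)C(=NNS(=O)(=O)c1ccc(C)cc1)c1c(OCc2ccc(OCc3ccccc3)c(OCc3ccccc3)c2)cc(OCc2ccccc2)cc1OCc1ccccc1 | intermediate

14 | methyl 2-diazo-2-{2,4-bis(benzyloxy)-6-[3,4-bis(benzyloxy)benzyloxy]phenyl}acetate | COC(=O)C(=[N+]=[N-])c1c(OCc2ccc(OCc3ccccc3)c(OCc3ccccc3)c2)cc(OCc2ccccc2)cc1OCc1ccccc1 | intermediate

15 | methyl (2S,3R)-4,6-bis(benzyloxy)-2-[3,4-bis(benzyloxy)phenyl]-2,3-dihydro-1-benzofuran-3-carboxylate (2,3-cis) | COC(=O)[C@H]1[C@@H](c2ccc(OCc3ccccc3)c(OCc3ccccc3)c2)Oc2cc(OCc3ccccc3)cc(OCc3ccccc3)c21 | intermediate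

16 | [(2S,3S)-4,6-bis(benzyloxy)-2-[3,4-bis(benzyloxy)phenyl]-2,3-dihydro-1-benzofuran-3-yl]methanol (2,3-cis) | OC[C@H]1[C@@H](c2ccc(OCc3ccccc3)c(OCc3ccccc3)c2)Oc2cc(OCc3ccccc3)cc(OCc3ccccc3)c21 | intermediate

17 | [(2S,3S)-4,6-bis(benzyloxy)-2-[3,4-bis(benzyloxy)phenyl]-7-bromo-2,3-dihydro-1-benzofuran-3-yl]methanol (2,3-cis) | OC[C@H]1[C@@H](c2ccc(OCc3ccccc3)c(OCc3ccccc3)c2)Oc2c(Br)c(OCc3ccccc3)cc(OCc3ccccc3)c21 | intermediate

18 | hepta-O-benzyl-ECG unit bonded through C4 (4β, trans to its C3 gallate) to C5 of the (2S,3S)-cis-7-bromo-dihydrobenzofuran-3-ylmethanol 17 | O=C(O[C@@H]1[C@@H](c2c(OCc5ccccc5)c(Br)c3c(c2OCc5ccccc5)[C@@H](CO)[C@@H](c2ccc(OCc5ccccc5)c(OCc5ccccc5)c2)O3)c2c(OCc5ccccc5)cc(OCc5ccccc5)cc2O[C@@H]1c1ccc(OCc5ccccc5)c(OCc5ccccc5)c1)c1cc(OCc5ccccc5)c(OCc5ccccc5)c(OCc5ccccc5)c1 | intermediate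

19 | aldehyde of 18: the CH2OH group is CHO, dihydrobenzofuran part (2S,3R), 2,3-cis | O=C(O[C@@H]1[C@@H](c2c(OCc5ccccc5)c(Br)c3c(c2OCc5ccccc5)[C@@H](C=O)[C@@H](c2ccc(OCc5ccccc5)c(OCc5ccccc5)c2)O3)c2c(OCc5ccccc5)cc(OCc5ccccc5)cc2O[C@@H]1c1ccc(OCc5ccccc5)c(OCc5ccccc5)c1)c1cc(OCc5ccccc5)c(OCc5ccccc5)c(OCc5ccccc5)c1 | intermediate

20 | 1-chloroalkyl gallate of 19: the formyl carbon is CH(Cl)–O–CO–C6H2(OBn)3 (both epimers at that carbon) | O=C(O[C@@H]1[C@@H](c2c(OCc5ccccc5)c(Br)c3c(c2OCc5ccccc5)[C@@H](C(Cl)OC(=O)c2cc(OCc5ccccc5)c(OCc5ccccc5)c(OCc5ccccc5)c2)[C@@H](c2ccc(OCc5ccccc5)c(OCc5ccccc5)c2)O3)c2c(OCc5ccccc5)cc(OCc5ccccc5)cc2O[C@@H]1c1ccc(OCc5ccccc5)c(OCc5ccccc5)c1)c1cc(OCc5ccccc5)c(OCc5ccccc5)c(OCc5ccccc5)c1 | intermediate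

21 | ring-expanded cation: 2-[3,4,5-tris(benzyloxy)phenyl]-1,3-dioxolan-2-ylium triflate cis-fused across C3–C4 of the new middle chroman, both oxygens on the face of the C2 aryl group | O=C(O[C@@H]1[C@@H](c2c(OCc5ccccc5)c(Br)c3c(c2OCc5ccccc5)[C@H]6OC(c7cc(OCc5ccccc5)c(OCc5ccccc5)c(OCc5ccccc5)c7)=[O+][C@H]6[C@@H](c2ccc(OCc5ccccc5)c(OCc5ccccc5)c2)O3)c2c(OCc5ccccc5)cc(OCc5ccccc5)cc2O[C@@H]1c1ccc(OCc5ccccc5)c(OCc5ccccc5)c1)c1cc(OCc5ccccc5)c(OCc5ccccc5)c(OCc5ccccc5)c1.[O-]S(=O)(=O)C(F)(F)F | intermediate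

22 | benzyl-protected 8-bromo trimer: [hepta-O-benzyl-ECG]-(4β→6)-[8-bromo-hepta-O-benzyl-ECG]-(4β→8)-[hepta-O-benzyl-ECG] | O=C(O[C@@H]1[C@@H](c2c(OCc5ccccc5)c(Br)c3c(c2OCc5ccccc5)[C@H](c2c(OCc5ccccc5)cc(OCc5ccccc5)c4c2O[C@H](c2ccc(OCc5ccccc5)c(OCc5ccccc5)c2)[C@H](OC(=O)c2cc(OCc5ccccc5)c(OCc5ccccc5)c(OCc5ccccc5)c2)C4)[C@@H](OC(=O)c2cc(OCc5ccccc5)c(OCc5ccccc5)c(OCc5ccccc5)c2)[C@@H](c2ccc(OCc5ccccc5)c(OCc5ccccc5)c2)O3)c2c(OCc5ccccc5)cc(OCc5ccccc5)cc2O[C@@H]1c1ccc(OCc5ccccc5)c(OCc5ccccc5)c1)c1cc(OCc5ccccc5)c(OCc5ccccc5)c(OCc5ccccc5)c1 | intermediate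

23 | ECG-(4β→6)-ECG-(4β→8)-ECG (CNP0183218.1) | O=C(O[C@@H]1[C@@H](c2c(O)cc3c(c2O)[C@H](c2c(O)cc(O)c4c2O[C@H](c2ccc(O)c(O)c2)[C@H](OC(=O)c2cc(O)c(O)c(O)c2)C4)[C@@H](OC(=O)c2cc(O)c(O)c(O)c2)[C@@H](c2ccc(O)c(O)c2)O3)c2c(O)cc(O)cc2O[C@@H]1c1ccc(O)c(O)c1)c1cc(O)c(O)c(O)c1 | target

**Totals and risks**

Total step count: 14. Longest linear sequence: 10 steps (8 → 10 → 12 → 14 → 15 → 16 → 17 → 18 → 19 → 22 → 23, steps 5–14).

The three steps most likely to fail:

Step 13 (carries the new method). What may go wrong: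
- a 1,2-hydride shift from C3 to the acyloxy-bearing carbon followed by loss of the C2 proton, which aromatises the five-membered ring instead of expanding it;
- migration of C2 instead of the aryl carbon, which reaches the same skeleton through a flavan-4-yl cation but leaves the C3 configuration to facial selectivity instead of stereospecific inversion;
- epimerisation of the cis formyl-bearing centre before acylation, which would carry through as the 2,3-trans series;
- opening of the bridged ion at the wrong carbon;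
- capture of the cation by ring A of a second substrate molecule.

Fallback by known chemistry, setting out from 6 and 7 and rejoining at 22: 6 is brominated at C8 (NBS, CH2Cl2, −78 °C) to 8-bromo-hepta-O-benzyl-ECG F1. F1 in excess is coupled with electrophile 7 (TMSOTf, CH2Cl2, −78 °C) through its only free ring A carbon C6 to give the 4β→6 dimer F2. DDQ and 2-ethoxyethanol in CH2Cl2 oxidise the only remaining flavan CH2 group (C4 of the brominated unit) to the 4β-(2-ethoxyethoxy) dimer F3. TMSOTf-mediated coupling of F3 with an excess of 6 then gives 22 by the usual gallate-assisted 3,4-trans arylation at C8 of 6.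

Step 8. What may go wrong: insertion into the benzylic C–H bond of the flanking O-benzyl group instead of the 3,4-bis(benzyloxy)benzyl ether, insufficient enantio- or cis-selectivity with the doubly ortho-substituted aryl carbenoid, or Buchner-type attack on a benzyl ring.

Fallback that avoids the carbenoid, setting out from 8 and rejoining at 15: oxidative annulation of phenol 8 with methyl 3-[3,4-bis(benzyloxy)phenyl]-3-oxopropanoate F4 (obtainable from commercial 3,4-bis(benzyloxy)acetophenone, NaH and dimethyl carbonate) under FeCl3 (cat.), (tBuO)2, 1,2-dichloroethane, 100 °C should give methyl 4,6-bis(benzyloxy)-2-[3,4-bis(benzyloxy)phenyl]-1-benzofuran-3-carboxylate F5. Asymmetric hydrogenation of the furan C2=C3 bond (H2, catalyst from Ru(cod)(2-methylallyl)2, the chiral imidazolinium salt SINpEt·HBF4 and KOtBu, ligand enantiomer chosen for the 2S,3R product) adds both hydrogens to one face and should give the cis ester 15 without any site-selectivity question.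

Step 10. What may go wrong: bromination at C5 instead of C7, or double bromination, either of which would misdirect or block the upper interflavan bond.

Fallback that places the halogen before the ring is made, setting out from 10 and rejoining at 17: NBS (CH2Cl2, 0 °C) should brominate 10 ortho to its chelated hydroxyl group to give methyl 2-[4,6-bis(benzyloxy)-3-bromo-2-hydroxyphenyl]-2-oxoacetate F6. Alkylation with 11 (K2CO3, DMF) gives the bromo keto ester F7; TsNHNH2 gives its tosylhydrazone F8 and DBU the bromo diazo ester F9. Rh2(PTTL)4 (whichever enantiomer leads to the 2S,3R series) in toluene at −60 °C gives methyl (2S,3R)-4,6-bis(benzyloxy)-2-[3,4-bis(benzyloxy)phenyl]-7-bromo-2,3-dihydro-1-benzofuran-3-carboxylate F10, and iBu2AlH (CH2Cl2, −78 °C) reduces the ester without touching the aryl bromide to give 17.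

Further compounds

F1 | step 13 | 8-bromo-hepta-O-benzyl-ECG, (2R,3R)-5,7-bis(benzyloxy)-2-[3,4-bis(benzyloxy)phenyl]-8-bromochroman-3-yl 3,4,5-tris(benzyloxy)benzoate | O=C(O[C@@H]1Cc2c(OCc5ccccc5)cc(OCc5ccccc5)c(Br)c2O[C@@H]1c1ccc(OCc5ccccc5)c(OCc5ccccc5)c1)c1cc(OCc5ccccc5)c(OCc5ccccc5)c(OCc5ccccc5)c1

F2 | step 13 | [hepta-O-benzyl-ECG]-(4β→6)-[8-bromo-hepta-O-benzyl-ECG] | O=C(O[C@@H]1[C@@H](c2c(OCc5ccccc5)c(Br)c3c(c2OCc5ccccc5)C[C@@H](OC(=O)c2cc(OCc5ccccc5)c(OCc5ccccc5)c(OCc5ccccc5)c2)[C@@H](c2ccc(OCc5ccccc5)c(OCc5ccccc5)c2)O3)c2c(OCc5ccccc5)cc(OCc5ccccc5)cc2O[C@@H]1c1ccc(OCc5ccccc5)c(OCc5ccccc5)c1)c1cc(OCc5ccccc5)c(OCc5ccccc5)c(OCc5ccccc5)c1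

F3 | step 13 | F2 carrying a 4β-(2-ethoxyethoxy) group on C4 of the brominated unit (trans to its C3 gallate) | O=C(O[C@@H]1[C@@H](c2c(OCc5ccccc5)c(Br)c3c(c2OCc5ccccc5)[C@H](OCCOCC)[C@@H](OC(=O)c2cc(OCc5ccccc5)c(OCc5ccccc5)c(OCc5ccccc5)c2)[C@@H](c2ccc(OCc5ccccc5)c(OCc5ccccc5)c2)O3)c2c(OCc5ccccc5)cc(OCc5ccccc5)cc2O[C@@H]1c1ccc(OCc5ccccc5)c(OCc5ccccc5)c1)c1cc(OCc5ccccc5)c(OCc5ccccc5)c(OCc5ccccc5)c1

F4 | step 8 | methyl 3-[3,4-bis(benzyloxy)phenyl]-3-oxopropanoate | COC(=O)CC(=O)c1ccc(OCc2ccccc2)c(OCc2ccccc2)c1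

F5 | step 8 | methyl 4,6-bis(benzyloxy)-2-[3,4-bis(benzyloxy)phenyl]-1-benzofuran-3-carboxylate | COC(=O)c1c(-c2ccc(OCc3ccccc3)c(OCc3ccccc3)c2)oc2cc(OCc3ccccc3)cc(OCc3ccccc3)c12

F6 | step 10 | methyl 2-[4,6-bis(benzyloxy)-3-bromo-2-hydroxyphenyl]-2-oxoacetate | COC(=O)C(=O)c1c(O)c(Br)c(OCc2ccccc2)cc1OCc1ccccc1

F7 | step 10 | methyl 2-{4,6-bis(benzyloxy)-2-[3,4-bis(benzyloxy)benzyloxy]-3-bromophenyl}-2-oxoacetate | COC(=O)C(=O)c1c(OCc2ccc(OCc3ccccc3)c(OCc3ccccc3)c2)c(Br)c(OCc2ccccc2)cc1OCc1ccccc1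

F8 | step 10 | p-toluenesulfonylhydrazone of F7 at the ketone carbon | COC(=O)C(=NNS(=O)(=O)c1ccc(C)cc1)c1c(OCc2ccc(OCc3ccccc3)c(OCc3ccccc3)c2)c(Br)c(OCc2ccccc2)cc1OCc1ccccc1

F9 | step 10 | methyl 2-diazo-2-{4,6-bis(benzyloxy)-2-[3,4-bis(benzyloxy)benzyloxy]-3-bromophenyl}acetate | COC(=O)C(=[N+]=[N-])c1c(OCc2ccc(OCc3ccccc3)c(OCc3ccccc3)c2)c(Br)c(OCc2ccccc2)cc1OCc1ccccc1

F10 | step 10 | methyl (2S,3R)-4,6-bis(benzyloxy)-2-[3,4-bis(benzyloxy)phenyl]-7-bromo-2,3-dihydro-1-benzofuran-3-carboxylate (2,3-cis) | COC(=O)[C@H]1[C@@H](c2ccc(OCc3ccccc3)c(OCc3ccccc3)c2)Oc2c(Br)c(OCc3ccccc3)cc(OCc3ccccc3)c21
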